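**Retrosynthetic overview**
- The target is the bis-MOM ketone minus two MOM groups. The ketone is cut at two bonds at once, C7–O and C6–C(O), back to a C6–C7 aryne of the chroman and the ring B propanoic acid.
- Feature used: in ring A (the benzo ring of the chroman) the ketone carbon sits on C6 between O5 and O7, and the free O7–H is on the neighbouring C7. A C6–C7 aryne takes oxygen and acyl carbon from one carboxylic acid at exactly these two atoms, so a C6 versus C8 acylation never has to be decided.
- Aryne precursor (5-MOM-oxy-6-trimethylsilyl-7-triflate of the chroman): from 5,7-dihydroxy-2,2-dimethylchroman-4-one (phloroglucinol plus 3-methylbut-2-enoic acid). The chelated O5–H leaves O7 for a carbamate; then C4 deoxygenation, O5 MOM, carbamate-directed C6 silylation, carbamate to triflate.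
- Acid: from 3,4-dihydroxybenzaldehyde by an O4 1,1-dimethylpropargyl ether, semihydrogenation, aromatic Claisen shift to the C5 prenyl group, O-methylation and a reductive Meldrum's acid homologation.
- Ring formation: only the pyran ring is built (first step); both benzene rings come from the starting materials.

Key step: step 15

Remark: the target has no stereocentre, so no configuration has to be set. Positions are numbered as in chroman (O1, C2 with the two methyl groups, benzo carbons C5 to C8).

**Route**

Step 1
Reactants: 1 phloroglucinol; 2 3-methylbut-2-enoic acid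
Product: 3 5,7-dihydroxy-2,2-dimethylchroman-4-one
Conditions: P2O5, MeSO3H, 70 °C
Reagents that add atoms: none
Why: Friedel–Crafts acylation of the symmetric, electron-rich triphenol followed by intramolecular oxa-Michael addition of an ortho hydroxyl closes the pyranone ring, and by symmetry only one chromanone can form.

Step 2
Reactants: 3 5,7-dihydroxy-2,2-dimethylchroman-4-one
Product: 4 5-hydroxy-2,2-dimethyl-4-oxochroman-7-yl N,N-diethylcarbamate
Conditions: Et2NCOCl, K2CO3, MeCN, 60 °C
Reagents that add atoms: N,N-diethylcarbamoyl chloride, CCN(CC)C(Cl)=O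
Why: O-carbamoylation of a phenoxide; O5–H is locked in a hydrogen bond to the C4 carbonyl and is far less acidic and nucleophilic than the vinylogous-acid O7–H, so only O7 should react.

Step 3
Reactants: 4 5-hydroxy-2,2-dimethyl-4-oxochroman-7-yl N,N-diethylcarbamate
Product: 6 5-hydroxy-2,2-dimethylchroman-7-yl N,N-diethylcarbamate, via ethyl carbonate 5 (not isolated)
Conditions: ClCO2Et, Et3N, THF, 0 °C; then NaBH4, H2O, 0 °C to rt
Reagents that add atoms: none
Why: Reductive deoxygenation of an ortho-hydroxyaryl ketone through its aryl ethyl carbonate: NaBH4 reduces the C4 ketone, the carbonate lets the benzylic oxygen leave via an ortho-quinone methide, and a second hydride adds at C4, while the tertiary carbamate is inert to borohydride.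

Step 4
Reactants: 6 5-hydroxy-2,2-dimethylchroman-7-yl N,N-diethylcarbamate
Product: 7 5-(methoxymethoxy)-2,2-dimethylchroman-7-yl N,N-diethylcarbamate
Conditions: MOMCl, i-Pr2NEt, CH2Cl2, 0 °C to rt
Reagents that add atoms: chloromethyl methyl ether, COCCl
Why: Williamson-type O-alkylation of the only free phenol with the reactive chloromethyl ether gives the MOM acetal.

Step 5
Reactants: 7 5-(methoxymethoxy)-2,2-dimethylchroman-7-yl N,N-diethylcarbamate
Product: 9 5-(methoxymethoxy)-2,2-dimethyl-6-(trimethylsilyl)chroman-7-yl N,N-diethylcarbamate, via C6 aryllithium 8 (not isolated)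
Conditions: s-BuLi, TMEDA, THF, −78 °C; then Me3SiCl, −78 °C to rt
Reagents that add atoms: chlorotrimethylsilane, C[Si](C)(C)Cl
Why: Directed ortho-metalation: C6–H lies between the two best lithium-coordinating groups (carbamate carbonyl and MOM oxygen) and is the most acidic ring proton, whereas C8–H has only the carbamate and the ring oxygen O1 shielded by the C2 methyl groups, and at −78 °C the aryllithium is silylated before the carbamoyl group can shift.

Step 6
Reactants: 9 5-(methoxymethoxy)-2,2-dimethyl-6-(trimethylsilyl)chroman-7-yl N,N-diethylcarbamate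
Product: 10 5-(methoxymethoxy)-2,2-dimethyl-6-(trimethylsilyl)chroman-7-ol
Conditions: LiAlH4, THF, 0 °C to reflux; neutral aqueous work-up
Reagents that add atoms: none
Why: Reductive cleavage of the aryl carbamate: hydride adds to the carbamate carbonyl and the phenoxide is expelled, while LiAlH4 touches neither the MOM acetal nor the aryl–silicon bond.

Step 7
Reactants: 10 5-(methoxymethoxy)-2,2-dimethyl-6-(trimethylsilyl)chroman-7-ol
Product: 11 5-(methoxymethoxy)-2,2-dimethyl-6-(trimethylsilyl)chroman-7-yl trifluoromethanesulfonate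
Conditions: Tf2O, pyridine, CH2Cl2, 0 °C
Reagents that add atoms: trifluoromethanesulfonic anhydride, O=S(=O)(OS(=O)(=O)C(F)(F)F)C(F)(F)F
Why: O-sulfonylation of the phenol gives the ortho-silylaryl triflate, and the MOM acetal should survive the cold, pyridine-buffered medium.

Step 8
Reactants: 12 3,4-dihydroxybenzaldehyde; 13 3-chloro-3-methylbut-1-yne
Product: 14 3-hydroxy-4-[(2-methylbut-3-yn-2-yl)oxy]benzaldehyde
Conditions: CuCl2·2H2O (cat.), DBU (1 equiv), MeCN, 0 °C
Reagents that add atoms: none
Why: Copper-catalysed propargylic etherification of a phenoxide through a copper allenylidene; with one equivalent of base only the more acidic O4–H, para to the aldehyde, is ionised, so the tertiary propargyl group should go to O4.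

Step 9
Reactants: 14 3-hydroxy-4-[(2-methylbut-3-yn-2-yl)oxy]benzaldehyde
Product: 15 3-(methoxymethoxy)-4-[(2-methylbut-3-yn-2-yl)oxy]benzaldehyde
Conditions: MOMCl, i-Pr2NEt, CH2Cl2, 0 °C to rt
Reagents that add atoms: chloromethyl methyl ether, COCCl
Why: Williamson-type O-alkylation of the remaining phenol gives the MOM acetal.

Step 10
Reactants: 15 3-(methoxymethoxy)-4-[(2-methylbut-3-yn-2-yl)oxy]benzaldehyde
Product: 16 3-(methoxymethoxy)-4-[(2-methylbut-3-en-2-yl)oxy]benzaldehyde
Conditions: H2 (1 atm), Pd/CaCO3 poisoned with Pb(OAc)2, quinoline, EtOAc, rt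
Reagents that add atoms: none
Why: Lindlar-type semihydrogenation of the terminal alkyne on lead-poisoned palladium stops at the alkene and leaves the aldehyde and the aryl ether intact.

Step 11
Reactants: 16 3-(methoxymethoxy)-4-[(2-methylbut-3-en-2-yl)oxy]benzaldehyde
Product: 17 4-hydroxy-3-(methoxymethoxy)-5-(3-methylbut-2-en-1-yl)benzaldehyde
Conditions: PhNEt2, 170 °C
Reagents that add atoms: none
Why: Aromatic Claisen rearrangement ([3,3]-sigmatropic shift) of the 1,1-dimethylallyl aryl ether delivers the allyl terminus to C5, the only free ortho position, which turns the branched ether into the linear prenyl group, and tautomerisation restores the phenol.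

Step 12
Reactants: 17 4-hydroxy-3-(methoxymethoxy)-5-(3-methylbut-2-en-1-yl)benzaldehyde
Product: 18 4-methoxy-3-(methoxymethoxy)-5-(3-methylbut-2-en-1-yl)benzaldehyde
Conditions: MeI, K2CO3, DMF, rt
Reagents that add atoms: iodomethane, CI
Why: Williamson O-methylation of the only free hydroxyl, which also removes the chance of the ortho-prenylphenol cyclising.

Step 13
Reactants: 18 4-methoxy-3-(methoxymethoxy)-5-(3-methylbut-2-en-1-yl)benzaldehyde; 19 2,2-dimethyl-1,3-dioxane-4,6-dione (Meldrum's acid)
Product: 21 5-[4-methoxy-3-(methoxymethoxy)-5-(3-methylbut-2-en-1-yl)benzyl]-2,2-dimethyl-1,3-dioxane-4,6-dione, via arylidene Meldrum's acid 20 (not isolated)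
Conditions: diethyl 2,6-dimethyl-1,4-dihydropyridine-3,5-dicarboxylate (Hantzsch ester), L-proline (cat.), EtOH, rt
Reagents that add atoms: none
Why: Tandem Knoevenagel condensation and conjugate transfer hydrogenation: only the doubly activated arylidene 20 is electrophilic enough to take hydride from the Hantzsch ester, so the isolated prenyl alkene is not reduced.

Step 14
Reactants: 21 5-[4-methoxy-3-(methoxymethoxy)-5-(3-methylbut-2-en-1-yl)benzyl]-2,2-dimethyl-1,3-dioxane-4,6-dione
Product: 23 3-[4-methoxy-3-(methoxymethoxy)-5-(3-methylbut-2-en-1-yl)phenyl]propanoic acid, via malonic acid 22 (not isolated)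
Conditions: pyridine–H2O (10:1), 100 °C
Reagents that add atoms: water, O
Why: Hydrolytic opening of the Meldrum's acid ring to the malonic acid and thermal decarboxylation give the propanoic acid in a buffered, non-acidic medium that spares the MOM acetal.

Step 15
Reactants: 11 5-(methoxymethoxy)-2,2-dimethyl-6-(trimethylsilyl)chroman-7-yl trifluoromethanesulfonate; 23 3-[4-methoxy-3-(methoxymethoxy)-5-(3-methylbut-2-en-1-yl)phenyl]propanoic acid
Product: 26 1-[7-hydroxy-5-(methoxymethoxy)-2,2-dimethylchroman-6-yl]-3-[4-methoxy-3-(methoxymethoxy)-5-(3-methylbut-2-en-1-yl)phenyl]propan-1-one, via cesium carboxylate 24 (not isolated), via aryne 25 (not isolated)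
Conditions: 23, Cs2CO3 (0.5 equiv), MeOH, rt, then evaporation to dryness; 11 (1.5 equiv), CsF (3 equiv), THF, 125 °C, sealed tube
Reagents that add atoms: none
Why: Fluoride attacks silicon of 11 and triflate leaves from C7 to give the C6–C7 aryne 25; the carboxylate oxygen of 24 adds at C7, and the C6 aryl anion then attacks the neighbouring ester carbonyl through a four-membered alkoxide that opens to the C7 phenoxide and the C6 ketone, so the C7–O and C6–C(O) bonds both come from one reagent. The closest known reaction type is the insertion of arynes from ortho-silylaryl triflates into the C–O bond of carboxylic acids to give ortho-hydroxyaryl ketones, an aryne form of the anionic Fries shift. No ring is closed and no stereocentre is formed. The step needs oxygen at C7 and not at C6: the C5 OMOM group beside the triple bond distorts the aryne and stabilises negative charge at C6 inductively, as in 3-alkoxybenzynes, so the nucleophile should attack the distal carbon C7. Protonation of the C6 anion to the plain aryl ester is the competing path, and the dry preformed cesium salt, which brings no acidic proton, together with the fast intramolecular acyl shift at 125 °C should hold it back. The MOM acetals, the methyl ether and the prenyl group offer fluoride and carboxylate no reactive site and should pass unchanged.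

Step 16
Reactants: 26 1-[7-hydroxy-5-(methoxymethoxy)-2,2-dimethylchroman-6-yl]-3-[4-methoxy-3-(methoxymethoxy)-5-(3-methylbut-2-en-1-yl)phenyl]propan-1-one
Product: 27 1-(5,7-dihydroxy-2,2-dimethylchroman-6-yl)-3-[3-hydroxy-4-methoxy-5-(3-methylbut-2-en-1-yl)phenyl]propan-1-one
Conditions: HCl (3 M aq.), MeOH, 40 °C
Reagents that add atoms: none
Why: Acid-catalysed acetal exchange with methanol removes both MOM groups, the one at O5 helped by the neighbouring ketone, and the ring B prenyl group has a methyl ether, not a free hydroxyl, at its ortho position and so cannot cyclise.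

**Compound list**
1 | phloroglucinol | Oc1cc(O)cc(O)c1 | starting material
2 | 3-methylbut-2-enoic acid | CC(C)=CC(=O)O | starting material
3 | 5,7-dihydroxy-2,2-dimethylchroman-4-one | CC1(C)CC(=O)c2c(O)cc(O)cc2O1 | intermediate
4 | 5-hydroxy-2,2-dimethyl-4-oxochroman-7-yl N,N-diethylcarbamate | CCN(CC)C(=O)Oc1cc(O)c2C(=O)CC(C)(C)Oc2c1 | intermediate
5 | 7-(diethylcarbamoyloxy)-2,2-dimethyl-4-oxochroman-5-yl ethyl carbonate | CCOC(=O)Oc1cc(OC(=O)N(CC)CC)cc2OC(C)(C)CC(=O)c12 | intermediate (not isolated)
6 | 5-hydroxy-2,2-dimethylchroman-7-yl N,N-diethylcarbamate | CCN(CC)C(=O)Oc1cc(O)c2CCC(C)(C)Oc2c1 | intermediate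
7 | 5-(methoxymethoxy)-2,2-dimethylchroman-7-yl N,N-diethylcarbamate | CCN(CC)C(=O)Oc1cc(OCOC)c2CCC(C)(C)Oc2c1 | intermediate
8 | [7-(diethylcarbamoyloxy)-5-(methoxymethoxy)-2,2-dimethylchroman-6-yl]lithium | [Li]c1c(OC(=O)N(CC)CC)cc2OC(C)(C)CCc2c1OCOC | intermediate (not isolated)
9 | 5-(methoxymethoxy)-2,2-dimethyl-6-(trimethylsilyl)chroman-7-yl N,N-diethylcarbamate | CCN(CC)C(=O)Oc1cc2OC(C)(C)CCc2c(OCOC)c1[Si](C)(C)C | intermediate
10 | 5-(methoxymethoxy)-2,2-dimethyl-6-(trimethylsilyl)chroman-7-ol | COCOc1c2CCC(C)(C)Oc2cc(O)c1[Si](C)(C)C | intermediate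
11 | 5-(methoxymethoxy)-2,2-dimethyl-6-(trimethylsilyl)chroman-7-yl trifluoromethanesulfonate | CC1(C)CCc2c(O1)cc(OS(=O)(=O)C(F)(F)F)c([Si](C)(C)C)c2OCOC | intermediate
12 | 3,4-dihydroxybenzaldehyde | O=Cc1ccc(O)c(O)c1 | starting material
13 | 3-chloro-3-methylbut-1-yne | C#CC(C)(C)Cl | starting material
14 | 3-hydroxy-4-[(2-methylbut-3-yn-2-yl)oxy]benzaldehyde | C#CC(C)(C)Oc1ccc(C=O)cc1O | intermediate
15 | 3-(methoxymethoxy)-4-[(2-methylbut-3-yn-2-yl)oxy]benzaldehyde | C#CC(C)(C)Oc1ccc(C=O)cc1OCOC | intermediate
16 | 3-(methoxymethoxy)-4-[(2-methylbut-3-en-2-yl)oxy]benzaldehyde | C=CC(C)(C)Oc1ccc(C=O)cc1OCOC | intermediate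
17 | 4-hydroxy-3-(methoxymethoxy)-5-(3-methylbut-2-en-1-yl)benzaldehyde | CC(C)=CCc1cc(C=O)cc(OCOC)c1O | intermediate
18 | 4-methoxy-3-(methoxymethoxy)-5-(3-methylbut-2-en-1-yl)benzaldehyde | COCOc1cc(C=O)cc(CC=C(C)C)c1OC | intermediate
19 | 2,2-dimethyl-1,3-dioxane-4,6-dione (Meldrum's acid) | CC1(C)OC(=O)CC(=O)O1 | starting material
20 | 5-[4-methoxy-3-(methoxymethoxy)-5-(3-methylbut-2-en-1-yl)benzylidene]-2,2-dimethyl-1,3-dioxane-4,6-dione | CC1(C)OC(=O)C(=Cc2cc(OCOC)c(OC)c(CC=C(C)C)c2)C(=O)O1 | intermediate (not isolated)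
21 | 5-[4-methoxy-3-(methoxymethoxy)-5-(3-methylbut-2-en-1-yl)benzyl]-2,2-dimethyl-1,3-dioxane-4,6-dione | CC1(C)OC(=O)C(Cc2cc(OCOC)c(OC)c(CC=C(C)C)c2)C(=O)O1 | intermediate
22 | 2-[4-methoxy-3-(methoxymethoxy)-5-(3-methylbut-2-en-1-yl)benzyl]malonic acid | OC(=O)C(Cc1cc(OCOC)c(OC)c(CC=C(C)C)c1)C(=O)O | intermediate (not isolated)
23 | 3-[4-methoxy-3-(methoxymethoxy)-5-(3-methylbut-2-en-1-yl)phenyl]propanoic acid | OC(=O)CCc1cc(OCOC)c(OC)c(CC=C(C)C)c1 | intermediate
24 | cesium 3-[4-methoxy-3-(methoxymethoxy)-5-(3-methylbut-2-en-1-yl)phenyl]propanoate | [Cs+].[O-]C(=O)CCc1cc(OCOC)c(OC)c(CC=C(C)C)c1 | intermediate (not isolated)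
25 | 5-(methoxymethoxy)-2,2-dimethyl-6,7-didehydrochroman (C6–C7 aryne) | COCOC1=C2CCC(C)(C)OC2=CC#C1 | intermediate (not isolated)
26 | 1-[7-hydroxy-5-(methoxymethoxy)-2,2-dimethylchroman-6-yl]-3-[4-methoxy-3-(methoxymethoxy)-5-(3-methylbut-2-en-1-yl)phenyl]propan-1-one | CC1(C)CCc2c(O1)cc(O)c(C(=O)CCc3cc(OCOC)c(OC)c(CC=C(C)C)c3)c2OCOC | intermediate
27 | 1-(5,7-dihydroxy-2,2-dimethylchroman-6-yl)-3-[3-hydroxy-4-methoxy-5-(3-methylbut-2-en-1-yl)phenyl]propan-1-one | COc1c(O)cc(CCC(=O)c2c(O)cc3c(c2O)CCC(C)(C)O3)cc1CC=C(C)C | target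

**Step count**
Total: 16 steps. Longest linear sequence: 9 steps (steps 1 to 7, then 15 and 16; the branch through steps 8 to 14 is equally long).

**Steps most likely to fail**

Step 15. The C6 aryl anion may be protonated before the acyl group shifts, so that only the aryl ester forms. The aryne may also be consumed by the product phenoxide or by an ene reaction with the prenyl alkene. The fallback makes the same C6 carbanion beside the same C7 ester without an aryne, by halogen–lithium exchange in a cold aprotic medium. It sets out from carbamate 7. Lithiation as in step 5 gives aryllithium 8, and a quench with I2 should give 6-iodo-5-(methoxymethoxy)-2,2-dimethylchroman-7-yl N,N-diethylcarbamate F1. KOH in EtOH at reflux hydrolyses the carbamate to 6-iodo-5-(methoxymethoxy)-2,2-dimethylchroman-7-ol F2. Esterification with acid 23 (EDC·HCl, DMAP, CH2Cl2) gives 6-iodo-5-(methoxymethoxy)-2,2-dimethylchroman-7-yl 3-[4-methoxy-3-(methoxymethoxy)-5-(3-methylbut-2-en-1-yl)phenyl]propanoate F3. t-BuLi (2 equiv) in THF/Et2O/pentane at −100 °C exchanges iodine for lithium, and the 1,3 oxygen-to-carbon acyl shift (anionic Fries rearrangement started by metal–halogen exchange) should give 26, where the route is rejoined.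

Step 5. Lithiation may occur in part at C8, between the carbamate and the ring oxygen, and the carbamoyl group may shift to carbon if the aryllithium warms before silylation. The fallback fixes the position with a halogen placed by the free O5–H, for which C6 is the only ortho position. It sets out from phenol 6. NBS with catalytic i-Pr2NH in CH2Cl2 (amine-mediated ortho-bromination of phenols) should give 6-bromo-5-hydroxy-2,2-dimethylchroman-7-yl N,N-diethylcarbamate F4. MOMCl and i-Pr2NEt give 6-bromo-5-(methoxymethoxy)-2,2-dimethylchroman-7-yl N,N-diethylcarbamate F5. Bromine–lithium exchange with n-BuLi in THF at −78 °C followed by Me3SiCl returns to 9.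

Step 8. The tertiary propargyl group may go to O3 or to both oxygens, and the copper-binding catechol may slow the substitution. The fallback is a protecting-group relay, so that the propargylic chloride meets a single free phenol. It sets out from 12. Allyl bromide, NaHCO3 and NaI in DMF at 40 °C (the established 4-O-selective alkylation of this aldehyde with a primary halide) give 4-(allyloxy)-3-hydroxybenzaldehyde F6. MOMCl and i-Pr2NEt give 4-(allyloxy)-3-(methoxymethoxy)benzaldehyde F7. Pd(PPh3)4 and morpholine in THF remove the allyl group to give 4-hydroxy-3-(methoxymethoxy)benzaldehyde F8. Propargylation of F8 with 13 (CuCl2·2H2O, DBU, MeCN, 0 °C) returns to 15.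

**Further compounds**
F1 | step 15 | 6-iodo-5-(methoxymethoxy)-2,2-dimethylchroman-7-yl N,N-diethylcarbamate | CCN(CC)C(=O)Oc1cc2OC(C)(C)CCc2c(OCOC)c1I
F2 | step 15 | 6-iodo-5-(methoxymethoxy)-2,2-dimethylchroman-7-ol | COCOc1c2CCC(C)(C)Oc2cc(O)c1I
F3 | step 15 | 6-iodo-5-(methoxymethoxy)-2,2-dimethylchroman-7-yl 3-[4-methoxy-3-(methoxymethoxy)-5-(3-methylbut-2-en-1-yl)phenyl]propanoate | COCOc1c2CCC(C)(C)Oc2cc(OC(=O)CCc3cc(OCOC)c(OC)c(CC=C(C)C)c3)c1I
F4 | step 5 | 6-bromo-5-hydroxy-2,2-dimethylchroman-7-yl N,N-diethylcarbamate | CCN(CC)C(=O)Oc1cc2OC(C)(C)CCc2c(O)c1Br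
F5 | step 5 | 6-bromo-5-(methoxymethoxy)-2,2-dimethylchroman-7-yl N,N-diethylcarbamate | CCN(CC)C(=O)Oc1cc2OC(C)(C)CCc2c(OCOC)c1Br
F6 | step 8 | 4-(allyloxy)-3-hydroxybenzaldehyde | C=CCOc1ccc(C=O)cc1O
F7 | step 8 | 4-(allyloxy)-3-(methoxymethoxy)benzaldehyde | C=CCOc1ccc(C=O)cc1OCOC
F8 | step 8 | 4-hydroxy-3-(methoxymethoxy)benzaldehyde | COCOc1cc(C=O)ccc1O
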